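## Retrosynthetic overview
1. The target comes from its tris-allyl-protected form (allyl ester plus two aryl allyl ethers) by deallylation with zerovalent palladium. The acetate is put on just before, after the benzylic silyl ether is removed.
2. The prenyl C=C comes from CO2 loss from a 3,3-dimethyl-β-lactone. The key C–C bond of that lactone is made by an intermolecular aldol addition of the lithium enolate of phenyl isobutyrate to the arylacetaldehyde of the complete diaryl ether.
3. The arylacetaldehyde comes from one-carbon homologation of the ring A aldehyde. The diaryl ether C–O bond comes from SNAr of the ring B phenol (fragment B) on a ring A fluoride activated by a para-CHO and an ortho-ester (fragment A).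
4. Fragment A comes from 4-fluoro-2-hydroxybenzaldehyde by directed ortho-lithiation and carboxylation. Fragment B comes from 2-hydroxy-4-methylbenzaldehyde by Dakin-type oxidation and phenolate hydroxymethylation.
5. Rings: both benzene rings are bought. The only ring made is the transient oxetan-2-one, formed in the key step and destroyed in the next step.

Assumption: the target has no stereocentre and no E/Z-isomeric double bond, so it is achiral and the given SMILES is its full stereochemical description. The one stereocentre created on the way (aldol step) is racemic and is erased one step later.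

## Route

Step 1
Reactants: 1 4-fluoro-2-hydroxybenzaldehyde
Product: 2 4-fluoro-2-(methoxymethoxy)benzaldehyde
Conditions: MOMCl (1.3 equiv), iPr2NEt (1.6 equiv), CH2Cl2, 0 °C to rt
Reagents that add atoms: chloromethyl methyl ether (MOMCl), COCCl
Why: Williamson-type O-alkylation of the phenol gives an acetal ether that is inert to n-BuLi and later acts as a strong directing group for lithiation.

Step 2
Reactants: 2 4-fluoro-2-(methoxymethoxy)benzaldehyde
Product: 3 2-[4-fluoro-2-(methoxymethoxy)phenyl]-1,3-dioxolane
Conditions: HOCH2CH2OH (3 equiv), PPTS (5 mol %), toluene, Dean–Stark, reflux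
Reagents that add atoms: ethylene glycol, OCCO
Why: Acid-catalysed acetalisation with azeotropic water removal masks the aldehyde against n-BuLi, and the weak acid PPTS leaves the aryl MOM ether intact.

Step 3
Reactants: 3 2-[4-fluoro-2-(methoxymethoxy)phenyl]-1,3-dioxolane
Product: 6 6-fluoro-3-formyl-2-hydroxybenzoic acid, via aryllithium 4 (not isolated), via lithium carboxylate 5 (not isolated)
Conditions: n-BuLi (1.1 equiv), THF, −78 °C, 1 h; CO2 (g), −78 to 0 °C; then 3 M aq HCl, THF, 50 °C
Reagents that add atoms: carbon dioxide, O=C=O; water, O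
Why: Directed ortho-metalation occurs only at the C–H flanked by the two cooperating directors OMOM and F (kept at −78 °C to avoid aryne formation), carboxylation fixes the acid carbon between them, and warm aqueous HCl then hydrolyses both acetals.

Step 4
Reactants: 6 6-fluoro-3-formyl-2-hydroxybenzoic acid
Product: 7 allyl 2-(allyloxy)-6-fluoro-3-formylbenzoate (fragment A)
Conditions: allyl bromide (2.6 equiv), K2CO3 (2.5 equiv), DMF, rt to 40 °C
Reagents that add atoms: allyl bromide, C=CCBr
Why: Double SN2 alkylation of carboxylate and phenolate installs in one operation the two ring A protecting groups that can be removed at the end without acid, base or hydrogen.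

Step 5
Reactants: 8 2-hydroxy-4-methylbenzaldehyde
Product: 9 2-(allyloxy)-4-methylbenzaldehyde
Conditions: allyl bromide (1.2 equiv), K2CO3 (1.5 equiv), DMF, rt
Reagents that add atoms: allyl bromide, C=CCBr
Why: Williamson ether synthesis on the only phenol fixes unambiguously which of the two later catechol oxygens carries the allyl group.

Step 6
Reactants: 9 2-(allyloxy)-4-methylbenzaldehyde
Product: 11 2-(allyloxy)-4-methylphenol, via aryl formate 10 (not isolated)
Conditions: 30% aq H2O2 (1.3 equiv), H2SO4 (cat.), MeOH, rt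
Reagents that add atoms: hydrogen peroxide, OO
Why: In this acid-catalysed Dakin-type (Baeyer–Villiger) oxidation the electron-rich aryl group migrates to oxygen, the aryl formate is methanolysed in situ, and H2O2 with acid does not epoxidise the allyl group.

Step 7
Reactants: 11 2-(allyloxy)-4-methylphenol
Product: 12 2-(allyloxy)-6-(hydroxymethyl)-4-methylphenol
Conditions: 37% aq CH2O (4 equiv), NaOH (1.1 equiv), H2O/MeOH, rt, 48 h; AcOH to pH 6
Reagents that add atoms: formaldehyde, C=O
Why: Lederer–Manasse hydroxymethylation, an aldol-type addition of the phenolate to formaldehyde, can only take place at the single free ortho position because the para and the other ortho position are blocked.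

Step 8
Reactants: 12 2-(allyloxy)-6-(hydroxymethyl)-4-methylphenol
Product: 13 2-(allyloxy)-6-{[(tert-butyldiphenylsilyl)oxy]methyl}-4-methylphenol (fragment B)
Conditions: TBDPSCl (1.05 equiv), imidazole (2.2 equiv), CH2Cl2, 0 °C to rt
Reagents that add atoms: tert-butylchlorodiphenylsilane (TBDPSCl), CC(C)(C)[Si](Cl)(c1ccccc1)c1ccccc1
Why: Silylation with the bulky chlorosilane selects the primary benzylic alcohol over the doubly ortho-substituted, hydrogen-bonded phenol, and the TBDPS ether tolerates the later aqueous acid, ylide, enolate and heat.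

Step 9
Reactants: 7 allyl 2-(allyloxy)-6-fluoro-3-formylbenzoate; 13 2-(allyloxy)-6-{[(tert-butyldiphenylsilyl)oxy]methyl}-4-methylphenol
Product: 14 allyl 2-(allyloxy)-6-[2-(allyloxy)-6-{[(tert-butyldiphenylsilyl)oxy]methyl}-4-methylphenoxy]-3-formylbenzoate
Conditions: K2CO3 (1.5 equiv), DMF, 70 °C
Reagents that add atoms: none
Why: Nucleophilic aromatic substitution (SNAr through a Meisenheimer complex) is fast because the fluoride sits para to the formyl and ortho to the ester group, fluoride is the only good leaving group, and the barely soluble KF formed does not attack the TBDPS ether at this temperature.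

Step 10
Reactants: 14 allyl 2-(allyloxy)-6-[2-(allyloxy)-6-{[(tert-butyldiphenylsilyl)oxy]methyl}-4-methylphenoxy]-3-formylbenzoate
Product: 15 allyl 2-(allyloxy)-6-[2-(allyloxy)-6-{[(tert-butyldiphenylsilyl)oxy]methyl}-4-methylphenoxy]-3-(2-methoxyvinyl)benzoate (E/Z mixture)
Conditions: Ph3P(CH2OMe)Cl (1.6 equiv), KOtBu (1.5 equiv), THF, 0 °C; then 14, 0 °C to rt
Reagents that add atoms: (methoxymethyl)triphenylphosphonium chloride, COC[P+](c1ccccc1)(c1ccccc1)c1ccccc1.[Cl-]
Why: Wittig olefination adds the missing carbon at the only aldehyde, the doubly ortho-substituted allyl ester is too hindered to react with the ylide, and the E/Z ratio is irrelevant because both isomers hydrolyse to the same aldehyde.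

Step 11
Reactants: 15 allyl 2-(allyloxy)-6-[2-(allyloxy)-6-{[(tert-butyldiphenylsilyl)oxy]methyl}-4-methylphenoxy]-3-(2-methoxyvinyl)benzoate
Product: 16 allyl 2-(allyloxy)-6-[2-(allyloxy)-6-{[(tert-butyldiphenylsilyl)oxy]methyl}-4-methylphenoxy]-3-(2-oxoethyl)benzoate
Conditions: 2 M aq HCl/THF (1:4), 40 °C; used at once
Reagents that add atoms: water, O
Why: Acid hydrolysis of the enol ether (C-protonation, hemiacetal, loss of methanol) releases the arylacetaldehyde under conditions that allyl ethers, the allyl ester and the acid-robust TBDPS ether survive.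

Step 12
Reactants: 17 phenol; 18 isobutyryl chloride
Product: 19 phenyl 2-methylpropanoate (phenyl isobutyrate)
Conditions: Et3N (1.2 equiv), CH2Cl2, 0 °C to rt
Reagents that add atoms: none
Why: Simple O-acylation of phenol with an acid chloride gives the activated ester whose phenoxide later serves as the leaving group for lactone closure.

Step 13 (key step)
Reactants: 16 allyl 2-(allyloxy)-6-[2-(allyloxy)-6-{[(tert-butyldiphenylsilyl)oxy]methyl}-4-methylphenoxy]-3-(2-oxoethyl)benzoate; 19 phenyl 2-methylpropanoate
Product: 22 allyl 2-(allyloxy)-6-[2-(allyloxy)-6-{[(tert-butyldiphenylsilyl)oxy]methyl}-4-methylphenoxy]-3-[(3,3-dimethyl-4-oxooxetan-2-yl)methyl]benzoate (racemic), via lithium enolate 20 (not isolated), via lithium aldolate 21 (not isolated)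
Conditions: 19 (1.4 equiv), LiN(iPr)2 (1.35 equiv), THF, −78 °C, 30 min; 16 added slowly, −78 °C, 1 h; warm to rt; aq NH4Cl
Reagents that add atoms: none
Why: Intermolecular aldol addition of the fully substituted lithium ester enolate to the aldehyde at −78 °C outruns enolisation, on warming the aldolate displaces phenoxide from the activated phenyl ester (gem-dimethyl-assisted lactonisation), and the new carbinol stereocentre is formed racemic on purpose because step 14 erases it.

Step 14
Reactants: 22 allyl 2-(allyloxy)-6-[2-(allyloxy)-6-{[(tert-butyldiphenylsilyl)oxy]methyl}-4-methylphenoxy]-3-[(3,3-dimethyl-4-oxooxetan-2-yl)methyl]benzoate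
Product: 23 allyl 2-(allyloxy)-6-[2-(allyloxy)-6-{[(tert-butyldiphenylsilyl)oxy]methyl}-4-methylphenoxy]-3-(3-methylbut-2-en-1-yl)benzoate
Conditions: o-xylene, 145 °C (reflux), 4–6 h
Reagents that add atoms: none
Why: Thermal [2+2] cycloreversion of the β-lactone (decarboxylative olefination) places the double bond exactly between the former carbinol and α-carbons, so only the prenyl isomer can form, two equal methyl groups leave no E/Z issue, and aromatic Claisen rearrangement of the aryl allyl ethers is still slow at 145 °C.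

Step 15
Reactants: 23 allyl 2-(allyloxy)-6-[2-(allyloxy)-6-{[(tert-butyldiphenylsilyl)oxy]methyl}-4-methylphenoxy]-3-(3-methylbut-2-en-1-yl)benzoate
Product: 24 allyl 2-(allyloxy)-6-[2-(allyloxy)-6-(hydroxymethyl)-4-methylphenoxy]-3-(3-methylbut-2-en-1-yl)benzoate
Conditions: Bu4NF (1.5 equiv), AcOH (1.5 equiv), THF, rt
Reagents that add atoms: none
Why: Fluoride-driven desilylation buffered with acetic acid frees the benzylic alcohol without ever forming a free alkoxide that could attack the neighbouring ester or trigger a Smiles rearrangement.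

Step 16
Reactants: 24 allyl 2-(allyloxy)-6-[2-(allyloxy)-6-(hydroxymethyl)-4-methylphenoxy]-3-(3-methylbut-2-en-1-yl)benzoate
Product: 25 allyl 6-[2-(acetoxymethyl)-6-(allyloxy)-4-methylphenoxy]-2-(allyloxy)-3-(3-methylbut-2-en-1-yl)benzoate
Conditions: Ac2O (1.5 equiv), pyridine (3 equiv), DMAP (5 mol %), CH2Cl2, 0 °C to rt
Reagents that add atoms: acetic anhydride, CC(=O)OC(C)=O
Why: DMAP-catalysed acetylation meets only one free hydroxyl group, since both phenols and the acid are still masked, so no chemoselectivity problem arises.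

Step 17
Reactants: 25 allyl 6-[2-(acetoxymethyl)-6-(allyloxy)-4-methylphenoxy]-2-(allyloxy)-3-(3-methylbut-2-en-1-yl)benzoate
Product: 26 7-O-acetylsecopenicillide C = 6-[2-(acetoxymethyl)-6-hydroxy-4-methylphenoxy]-2-hydroxy-3-(3-methylbut-2-en-1-yl)benzoic acid
Conditions: Pd(PPh3)4 (10 mol %), morpholine (10 equiv), THF, rt; cold 5% aq citric acid work-up
Reagents that add atoms: none
Why: In this Tsuji–Trost-type deallylation zerovalent palladium ionises the allyl ester and both aryl allyl ethers to π-allyl complexes that morpholine captures, while the prenyl C=C (no leaving group) and the benzylic acetate (not ionised by Pd(PPh3)4 at rt and not aminolysed in this time) stay untouched.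

## Compound list
1 | 4-fluoro-2-hydroxybenzaldehyde | O=Cc1ccc(F)cc1O | starting material
2 | 4-fluoro-2-(methoxymethoxy)benzaldehyde | COCOc1cc(F)ccc1C=O | intermediate
3 | 2-[4-fluoro-2-(methoxymethoxy)phenyl]-1,3-dioxolane | COCOc1cc(F)ccc1C1OCCO1 | intermediate
4 | [3-(1,3-dioxolan-2-yl)-6-fluoro-2-(methoxymethoxy)phenyl]lithium | [Li]c1c(F)ccc(C2OCCO2)c1OCOC | intermediate
5 | lithium 3-(1,3-dioxolan-2-yl)-6-fluoro-2-(methoxymethoxy)benzoate | [Li+].[O-]C(=O)c1c(F)ccc(C2OCCO2)c1OCOC | intermediate
6 | 6-fluoro-3-formyl-2-hydroxybenzoic acid | O=Cc1ccc(F)c(C(=O)O)c1O | intermediate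
7 | allyl 2-(allyloxy)-6-fluoro-3-formylbenzoate (fragment A) | C=CCOC(=O)c1c(F)ccc(C=O)c1OCC=C | intermediate
8 | 2-hydroxy-4-methylbenzaldehyde | Cc1ccc(C=O)c(O)c1 | starting material
9 | 2-(allyloxy)-4-methylbenzaldehyde | C=CCOc1cc(C)ccc1C=O | intermediate
10 | 2-(allyloxy)-4-methylphenyl formate | C=CCOc1cc(C)ccc1OC=O | intermediate
11 | 2-(allyloxy)-4-methylphenol | C=CCOc1cc(C)ccc1O | intermediate
12 | 2-(allyloxy)-6-(hydroxymethyl)-4-methylphenol | C=CCOc1cc(C)cc(CO)c1O | intermediate
13 | 2-(allyloxy)-6-{[(tert-butyldiphenylsilyl)oxy]methyl}-4-methylphenol (fragment B) | C=CCOc1cc(C)cc(CO[Si](c2ccccc2)(c2ccccc2)C(C)(C)C)c1O | intermediate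
14 | diaryl ether aldehyde: allyl 2-(allyloxy)-6-[2-(allyloxy)-6-{[(tert-butyldiphenylsilyl)oxy]methyl}-4-methylphenoxy]-3-formylbenzoate | C=CCOC(=O)c1c(Oc2c(OCC=C)cc(C)cc2CO[Si](c3ccccc3)(c3ccccc3)C(C)(C)C)ccc(C=O)c1OCC=C | intermediate
15 | enol ether (E/Z mixture): same skeleton with 3-(2-methoxyvinyl) | C=CCOC(=O)c1c(Oc2c(OCC=C)cc(C)cc2CO[Si](c3ccccc3)(c3ccccc3)C(C)(C)C)ccc(C=COC)c1OCC=C | intermediate
16 | arylacetaldehyde: same skeleton with 3-(2-oxoethyl) | C=CCOC(=O)c1c(Oc2c(OCC=C)cc(C)cc2CO[Si](c3ccccc3)(c3ccccc3)C(C)(C)C)ccc(CC=O)c1OCC=C | intermediate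
17 | phenol | Oc1ccccc1 | starting material
18 | isobutyryl chloride | CC(C)C(=O)Cl | starting material
19 | phenyl 2-methylpropanoate | CC(C)C(=O)Oc1ccccc1 | intermediate
20 | lithium enolate of phenyl 2-methylpropanoate | CC(C)=C([O-])Oc1ccccc1.[Li+] | intermediate
21 | lithium aldolate (racemic): same skeleton with 3-[2-oxido-3,3-dimethyl-4-oxo-4-phenoxybutyl] | C=CCOC(=O)c1c(Oc2c(OCC=C)cc(C)cc2CO[Si](c3ccccc3)(c3ccccc3)C(C)(C)C)ccc(CC([O-])C(C)(C)C(=O)Oc2ccccc2)c1OCC=C.[Li+] | intermediate
22 | β-lactone (racemic): same skeleton with 3-[(3,3-dimethyl-4-oxooxetan-2-yl)methyl] | C=CCOC(=O)c1c(Oc2c(OCC=C)cc(C)cc2CO[Si](c3ccccc3)(c3ccccc3)C(C)(C)C)ccc(CC2OC(=O)C2(C)C)c1OCC=C | intermediate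
23 | prenyl arene: same skeleton with 3-(3-methylbut-2-en-1-yl) | C=CCOC(=O)c1c(Oc2c(OCC=C)cc(C)cc2CO[Si](c3ccccc3)(c3ccccc3)C(C)(C)C)ccc(CC=C(C)C)c1OCC=C | intermediate
24 | allyl 2-(allyloxy)-6-[2-(allyloxy)-6-(hydroxymethyl)-4-methylphenoxy]-3-(3-methylbut-2-en-1-yl)benzoate | C=CCOC(=O)c1c(Oc2c(OCC=C)cc(C)cc2CO)ccc(CC=C(C)C)c1OCC=C | intermediate
25 | allyl 6-[2-(acetoxymethyl)-6-(allyloxy)-4-methylphenoxy]-2-(allyloxy)-3-(3-methylbut-2-en-1-yl)benzoate | C=CCOC(=O)c1c(Oc2c(OCC=C)cc(C)cc2COC(C)=O)ccc(CC=C(C)C)c1OCC=C | intermediate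
26 | 7-O-acetylsecopenicillide C (achiral) | CC(=O)OCc1cc(C)cc(O)c1Oc1ccc(CC=C(C)C)c(O)c1C(=O)O | target

## Step count and risks
Total step count: 17. Longest linear sequence: 12 steps (steps 1–4 or steps 5–8, followed by steps 9, 10, 11, 13, 14, 15, 16 and 17).

**Step 13 (aldol addition and lactonisation).**
- Risk: the basic enolate may enolise the arylacetaldehyde, or the aldolate may be captured by a second aldehyde molecule.
- The fallback sets out from 19 and 16 and comes back at 22. It keeps the same aldol bond but separates C–C bond formation from ring closure.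
- Compound 19 is converted with LiN(iPr)2 and Me3SiCl (THF, −78 °C) into the silyl ketene acetal trimethyl[(2-methyl-1-phenoxyprop-1-en-1-yl)oxy]silane F1.
- A Mukaiyama aldol addition of this acetal to 16 (BF3·OEt2, CH2Cl2, −78 °C) has no base present, so no enolisation can occur. After aqueous work-up it gives the racemic β-hydroxy phenyl ester F2.
- One equivalent of LiN(SiMe3)2 (THF, −78 to 0 °C) then closes the ring with loss of phenoxide to give 22.

**Step 14 (thermolysis).**
- Risk: decarboxylation may need longer heating than the two aryl allyl ethers tolerate before Claisen rearrangement sets in.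
- The fallback sets out from 22 and comes back at 23, and it avoids high temperature altogether.
- LiOH (THF/H2O, 0 °C to rt) opens the strained lactone while the hindered allyl benzoate stays intact. This gives the racemic β-hydroxy acid F3.
- N,N-dimethylformamide dineopentyl acetal (toluene, 80 °C) then brings about a decarboxylative dehydration, a Grob-type fragmentation of the O-activated hydroxy carboxylate. It forms the same regiodefined double bond of 23.

**Step 11 (release of the arylacetaldehyde).**
- Risk: the acid needed to hydrolyse the styryl-type enol ether may also cause self-condensation of the sensitive aldehyde or partial desilylation.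
- The fallback sets out from 14, bypasses 15 and comes back at 16.
- Corey–Chaykovsky epoxidation (Me3SI, NaH, DMSO/THF, 0 °C) gives the racemic aryl oxirane F4.
- A Meinwald rearrangement with InCl3 (10 mol %, THF, rt) opens it at the benzylic carbon, which is stabilised by the ortho-allyloxy and para-aryloxy groups. A hydride shift then gives 16 without any aqueous Brønsted acid.

## Further compounds
F1 | step 13 | trimethyl[(2-methyl-1-phenoxyprop-1-en-1-yl)oxy]silane | CC(C)=C(O[Si](C)(C)C)Oc1ccccc1
F2 | step 13 | allyl 2-(allyloxy)-6-[2-(allyloxy)-6-{[(tert-butyldiphenylsilyl)oxy]methyl}-4-methylphenoxy]-3-(2-hydroxy-3,3-dimethyl-4-oxo-4-phenoxybutyl)benzoate (racemic) | C=CCOC(=O)c1c(Oc2c(OCC=C)cc(C)cc2CO[Si](c3ccccc3)(c3ccccc3)C(C)(C)C)ccc(CC(O)C(C)(C)C(=O)Oc2ccccc2)c1OCC=C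
F3 | step 14 | 4-{2-(allyloxy)-3-[(allyloxy)carbonyl]-4-[2-(allyloxy)-6-{[(tert-butyldiphenylsilyl)oxy]methyl}-4-methylphenoxy]phenyl}-3-hydroxy-2,2-dimethylbutanoic acid (racemic) | C=CCOC(=O)c1c(Oc2c(OCC=C)cc(C)cc2CO[Si](c3ccccc3)(c3ccccc3)C(C)(C)C)ccc(CC(O)C(C)(C)C(=O)O)c1OCC=C
F4 | step 11 | allyl 2-(allyloxy)-6-[2-(allyloxy)-6-{[(tert-butyldiphenylsilyl)oxy]methyl}-4-methylphenoxy]-3-(oxiran-2-yl)benzoate (racemic) | C=CCOC(=O)c1c(Oc2c(OCC=C)cc(C)cc2CO[Si](c3ccccc3)(c3ccccc3)C(C)(C)C)ccc(C2CO2)c1OCC=C
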